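**Retrosynthetic overview**

1. The plan rests on the two Ar–CH2–CH2–Ar′ bridges. Each ends in a 4-hydroxy-3-methoxyphenyl ring, so the CH2 bonded to that ring is the aldehyde carbon of vanillin, used with reversed polarity as a 2-lithio-1,3-dithiane.
2. Both CH2–CH2 bonds are cut at once, giving two lithiodithianes and a bis(bromomethyl) diarylmethane. Its bromomethyl groups sit ortho (ring A) and para (ring B) to the central CH2. Raney Ni and hydrogenolysis finish the synthesis.
3. The dibromide comes from a 3-arylphthalide by reductive C–O opening (Et3SiH/CF3CO2H), LiAlH4 reduction and Appel bromination.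
4. The phthalide comes from a ring B aryllithium (2-benzyloxy-6-methoxy, from methyl 4-bromo-3,5-dihydroxybenzoate) and a ring A 2-formylbenzoate (from methyl 3,5-dimethoxybenzoate, with BCl3 telling the two methoxy groups apart).
5. Ring order: all four benzene rings are bought and no ring of the target is built. A lactone ring is closed in step 8 and opened in step 9; two dithiane rings are made in step 12 and removed in step 14.

Key step: step 13

Remark on the chemistry: the target has no stereocentre. The only stereocentre on the route is C3 of lactone 12, which is formed racemic and removed in step 9.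

**Route**

Step 1
Reactants: 1 methyl 3,5-dimethoxybenzoate
Product: 2 methyl 2-formyl-3,5-dimethoxybenzoate
Conditions: Cl2CHOMe, TiCl4, CH2Cl2, −10 °C → rt; then ice/H2O
Reagents that add atoms: dichloromethyl methyl ether, COC(Cl)Cl (formyl carbon); water, O (formyl oxygen on hydrolytic work-up)
Why: Rieche formylation should attack the carbon between the ester and one methoxy group, which is para to the other methoxy group and less crowded than the carbon flanked by both methoxy groups.

Step 2
Reactants: 2 methyl 2-formyl-3,5-dimethoxybenzoate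
Product: 3 methyl 2-formyl-3-hydroxy-5-methoxybenzoate
Conditions: BCl3 (1.2 equiv), CH2Cl2, −78 → 0 °C; H2O
Reagents that add atoms: none
Why: Chelation-controlled ether cleavage: BCl3 bridges the aldehyde oxygen and the neighbouring methoxy oxygen, so only the methoxy group ortho to the formyl group should be cleaved, while the para methoxy group and the ester have no such chelate.

Step 3
Reactants: 3 methyl 2-formyl-3-hydroxy-5-methoxybenzoate
Product: 4 methyl 3-(benzyloxy)-2-formyl-5-methoxybenzoate
Conditions: BnBr, K2CO3, DMF, 60 °C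
Reagents that add atoms: benzyl bromide, BrCc1ccccc1
Why: Williamson etherification of the hydrogen-bonded phenol; the aldehyde and ester have no enolisable position and should tolerate carbonate.

Step 4
Reactants: 5 methyl 4-bromo-3,5-dihydroxybenzoate
Product: 6 methyl 3-(benzyloxy)-4-bromo-5-hydroxybenzoate
Conditions: BnBr (1.0 equiv), K2CO3 (1.0 equiv), DMF, rt
Reagents that add atoms: benzyl bromide, BrCc1ccccc1
Why: Williamson etherification with one equivalent of halide on a symmetric diphenol should give the mono-ether as the main component of a statistical mixture, from which the polar diol (recycled) and the non-polar diether are easily separated.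

Step 5
Reactants: 6 methyl 3-(benzyloxy)-4-bromo-5-hydroxybenzoate
Product: 7 methyl 3-(benzyloxy)-4-bromo-5-methoxybenzoate
Conditions: MeI, K2CO3, acetone, reflux
Reagents that add atoms: iodomethane, CI
Why: Williamson methylation of the one remaining phenol fixes the OBn/OMe pattern of ring B.

Step 6
Reactants: 7 methyl 3-(benzyloxy)-4-bromo-5-methoxybenzoate
Product: 8 [3-(benzyloxy)-4-bromo-5-methoxyphenyl]methanol
Conditions: iBu2AlH (2.5 equiv), CH2Cl2, −78 → 0 °C; aq. potassium sodium tartrate
Reagents that add atoms: none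
Why: Hydride reduction of the ester to the primary alcohol; iBu2AlH should leave the aryl bromide and the benzyl ether untouched.

Step 7
Reactants: 8 [3-(benzyloxy)-4-bromo-5-methoxyphenyl]methanol
Product: 9 {[3-(benzyloxy)-4-bromo-5-methoxyphenyl]methoxy}(tert-butyl)dimethylsilane
Conditions: TBSCl, imidazole, DMF, rt
Reagents that add atoms: tert-butyldimethylsilyl chloride, CC(C)(C)[Si](C)(C)Cl
Why: Silylation masks the acidic hydroxyl before the bromine–lithium exchange.

Step 8
Reactants: 9 {[3-(benzyloxy)-4-bromo-5-methoxyphenyl]methoxy}(tert-butyl)dimethylsilane; 4 methyl 3-(benzyloxy)-2-formyl-5-methoxybenzoate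
Product: 12 racemic 4-(benzyloxy)-3-[2-(benzyloxy)-4-({[tert-butyl(dimethyl)silyl]oxy}methyl)-6-methoxyphenyl]-6-methoxy-2-benzofuran-1(3H)-one (3-arylphthalide), via ring B aryllithium 10 (not isolated), via lithium alkoxide adduct 11 (not isolated)
Conditions: 9, n-BuLi (1.05 equiv), THF, −78 °C, 20 min; then 4, THF, −78 °C → rt; aq. NH4Cl
Reagents that add atoms: none
Why: Bromine–lithium exchange at −78 °C outruns deprotonation of the benzyl ether, the aryllithium adds to the aldehyde rather than the ester, and the alkoxide closes onto the ortho ester (the standard 3-arylphthalide synthesis from 2-formylbenzoates); the new stereocentre is uncontrolled and is removed in step 9.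

Step 9
Reactants: 12 racemic 3-arylphthalide
Product: 13 3-(benzyloxy)-2-{[2-(benzyloxy)-4-(hydroxymethyl)-6-methoxyphenyl]methyl}-5-methoxybenzoic acid
Conditions: Et3SiH (5 equiv), CF3CO2H–CH2Cl2 (1:4), 0 °C → rt; H2O added, rt; then K2CO3, MeOH–H2O; acidify to pH 3
Reagents that add atoms: none
Why: Ionic hydrogenation: the acid ionises the lactone C3–O bond to a benzhydryl cation stabilised by ortho and para alkoxy groups on both rings, Et3SiH traps it irreversibly (known reductive opening of 3-arylphthalides to 2-benzylbenzoic acids), the silyl ether is cleaved in the same medium, and the blocked ortho positions of ring B exclude anthrone formation.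

Step 10
Reactants: 13 3-(benzyloxy)-2-{[2-(benzyloxy)-4-(hydroxymethyl)-6-methoxyphenyl]methyl}-5-methoxybenzoic acid
Product: 14 [3-(benzyloxy)-2-{[2-(benzyloxy)-4-(hydroxymethyl)-6-methoxyphenyl]methyl}-5-methoxyphenyl]methanol
Conditions: LiAlH4 (3 equiv), THF, 0 °C → reflux; H2O/NaOH work-up
Reagents that add atoms: none
Why: LiAlH4 reduction of the carboxylic acid to the primary benzylic alcohol; aryl benzyl and methyl ethers are inert.

Step 11
Reactants: 14 [3-(benzyloxy)-2-{[2-(benzyloxy)-4-(hydroxymethyl)-6-methoxyphenyl]methyl}-5-methoxyphenyl]methanol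
Product: 15 1-(benzyloxy)-2-{[2-(benzyloxy)-4-(bromomethyl)-6-methoxyphenyl]methyl}-3-(bromomethyl)-5-methoxybenzene (bis(bromomethyl) diarylmethane)
Conditions: CBr4 (2.6 equiv), PPh3 (2.6 equiv), CH2Cl2, 0 °C → rt
Reagents that add atoms: tetrabromomethane, BrC(Br)(Br)Br
Why: Appel bromination converts both primary benzylic alcohols under neutral conditions; both carbons are meta to the ring oxygens, so the bromides should be stable and isolable.

Step 12
Reactants: 16 4-(benzyloxy)-3-methoxybenzaldehyde (O-benzylvanillin); 17 propane-1,3-dithiol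
Product: 18 2-[4-(benzyloxy)-3-methoxyphenyl]-1,3-dithiane
Conditions: BF3·OEt2 (0.2 equiv), CH2Cl2, 0 °C → rt
Reagents that add atoms: none
Why: Lewis-acid-catalysed thioacetalisation of an aromatic aldehyde; the benzyl ether tolerates catalytic BF3 at this temperature.

Step 13
Reactants: 15 bis(bromomethyl) diarylmethane; 18 2-[4-(benzyloxy)-3-methoxyphenyl]-1,3-dithiane (2.4 equiv)
Product: 22 tetra-O-benzyl bis(dithiane): 2,2′-disubstituted bis(1,3-dithiane) in which each former CH2Br carbon is bonded to C2 of a 2-[4-(benzyloxy)-3-methoxyphenyl]-1,3-dithiane, via 2-lithio-1,3-dithiane 19 (not isolated), via ring B arm monoadduct 20 (not isolated), via ring A arm monoadduct 21 (not isolated)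
Conditions: 18, n-BuLi (2.4 equiv), THF, −78 → −20 °C, 1 h; then 15, THF, −78 °C → rt
Reagents that add atoms: none
Why: n-BuLi removes the C2 proton of 18, which is benzylic and flanked by two sulfur atoms and far more acidic than the benzyl ether CH2, and the resulting acyl-anion equivalent 19 displaces bromide from each primary benzylic carbon of 15 by SN2, through the mono-adducts 20 and 21 to 22. This is a Corey–Seebach dithiane alkylation, and the closest known case is the alkylation of 2-aryl-2-lithio-1,3-dithianes with benzylic bromides on the way to bibenzyls and lignans. No ring is closed and no stereocentre is formed. The step needs only chemoselectivity and completeness: both bromides are primary, have no β-hydrogen to eliminate, sit meta to the ring oxygens so they do not ionise, and are insulated from one another by the central CH2, so the second alkylation should be as easy as the first. The central diarylmethane CH2 lies between two electron-rich rings and is less acidic than the dithiane, so proton transfer should not compete, and a small excess of 19 with slow warming from −78 °C limits electron-transfer coupling.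

Step 14
Reactants: 22 tetra-O-benzyl bis(dithiane)
Product: 23 tetra-O-benzyl target: 1-(benzyloxy)-2-({2-(benzyloxy)-4-[2-(4-(benzyloxy)-3-methoxyphenyl)ethyl]-6-methoxyphenyl}methyl)-3-[2-(4-(benzyloxy)-3-methoxyphenyl)ethyl]-5-methoxybenzene
Conditions: Raney Ni (W-2, excess), EtOH–THF, reflux; filtration, chromatography
Reagents that add atoms: none
Why: Raney Ni hydrogenolysis of the C–S bonds (Mozingo desulfurisation) turns each thioketal carbon into CH2; any benzyl ether lost here is harmless because step 15 removes all four.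

Step 15
Reactants: 23 tetra-O-benzyl target
Product: 24 target CNP0079001.0: 3-{[2-hydroxy-4-[2-(4-hydroxy-3-methoxyphenyl)ethyl]-6-methoxyphenyl]methyl}-2... written out as 2-({2-hydroxy-4-[2-(4-hydroxy-3-methoxyphenyl)ethyl]-6-methoxyphenyl}methyl)-3-[2-(4-hydroxy-3-methoxyphenyl)ethyl]-5-methoxyphenol
Conditions: H2 (1 atm), 10% Pd/C, EtOAc–MeOH, rt
Reagents that add atoms: none
Why: Catalytic hydrogenolysis of the four aryl benzyl ethers should release the tetraphenol; nothing else in the molecule is reducible under these conditions.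

**Compound list**

1 | methyl 3,5-dimethoxybenzoate | COC(=O)c1cc(OC)cc(OC)c1 | starting material
2 | methyl 2-formyl-3,5-dimethoxybenzoate | COC(=O)c1cc(OC)cc(OC)c1C=O | intermediate
3 | methyl 2-formyl-3-hydroxy-5-methoxybenzoate | COC(=O)c1cc(OC)cc(O)c1C=O | intermediate
4 | methyl 3-(benzyloxy)-2-formyl-5-methoxybenzoate | COC(=O)c1cc(OC)cc(OCc2ccccc2)c1C=O | intermediate
5 | methyl 4-bromo-3,5-dihydroxybenzoate | COC(=O)c1cc(O)c(Br)c(O)c1 | starting material
6 | methyl 3-(benzyloxy)-4-bromo-5-hydroxybenzoate | COC(=O)c1cc(O)c(Br)c(OCc2ccccc2)c1 | intermediate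
7 | methyl 3-(benzyloxy)-4-bromo-5-methoxybenzoate | COC(=O)c1cc(OC)c(Br)c(OCc2ccccc2)c1 | intermediate
8 | [3-(benzyloxy)-4-bromo-5-methoxyphenyl]methanol | OCc1cc(OC)c(Br)c(OCc2ccccc2)c1 | intermediate
9 | {[3-(benzyloxy)-4-bromo-5-methoxyphenyl]methoxy}(tert-butyl)dimethylsilane | CC(C)(C)[Si](C)(C)OCc1cc(OC)c(Br)c(OCc2ccccc2)c1 | intermediate
10 | ring B aryllithium: [2-(benzyloxy)-4-({[tert-butyl(dimethyl)silyl]oxy}methyl)-6-methoxyphenyl]lithium | [Li]c1c(OC)cc(CO[Si](C)(C)C(C)(C)C)cc1OCc1ccccc1 | intermediate
11 | lithium alkoxide adduct of 10 and 4 (open-chain benzhydrol ester) | COC(=O)c1cc(OC)cc(OCc2ccccc2)c1C(O[Li])c1c(OC)cc(CO[Si](C)(C)C(C)(C)C)cc1OCc1ccccc1 | intermediate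
12 | racemic 4-(benzyloxy)-3-[2-(benzyloxy)-4-({[tert-butyl(dimethyl)silyl]oxy}methyl)-6-methoxyphenyl]-6-methoxy-2-benzofuran-1(3H)-one | O=C1OC(c2c(OC)cc(CO[Si](C)(C)C(C)(C)C)cc2OCc2ccccc2)c2c1cc(OC)cc2OCc1ccccc1 | intermediate
13 | 3-(benzyloxy)-2-{[2-(benzyloxy)-4-(hydroxymethyl)-6-methoxyphenyl]methyl}-5-methoxybenzoic acid | OC(=O)c1cc(OC)cc(OCc2ccccc2)c1Cc1c(OC)cc(CO)cc1OCc1ccccc1 | intermediate
14 | [3-(benzyloxy)-2-{[2-(benzyloxy)-4-(hydroxymethyl)-6-methoxyphenyl]methyl}-5-methoxyphenyl]methanol | OCc1cc(OC)cc(OCc2ccccc2)c1Cc1c(OC)cc(CO)cc1OCc1ccccc1 | intermediate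
15 | 1-(benzyloxy)-2-{[2-(benzyloxy)-4-(bromomethyl)-6-methoxyphenyl]methyl}-3-(bromomethyl)-5-methoxybenzene | COc1cc(CBr)c(Cc2c(OCc3ccccc3)cc(CBr)cc2OC)c(OCc2ccccc2)c1 | intermediate
16 | 4-(benzyloxy)-3-methoxybenzaldehyde | O=Cc1ccc(OCc2ccccc2)c(OC)c1 | starting material
17 | propane-1,3-dithiol | SCCCS | starting material
18 | 2-[4-(benzyloxy)-3-methoxyphenyl]-1,3-dithiane | COc1cc(C2SCCCS2)ccc1OCc1ccccc1 | intermediate
19 | 2-[4-(benzyloxy)-3-methoxyphenyl]-2-lithio-1,3-dithiane | COc1cc(C2([Li])SCCCS2)ccc1OCc1ccccc1 | intermediate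
20 | mono-adduct alkylated at the ring B arm (ring A CH2Br intact) | COc1cc(CBr)c(Cc2c(OCc3ccccc3)cc(CC3(SCCCS3)c3ccc(OCc4ccccc4)c(OC)c3)cc2OC)c(OCc2ccccc2)c1 | intermediate
21 | mono-adduct alkylated at the ring A arm (ring B CH2Br intact) | COc1cc(CC2(SCCCS2)c2ccc(OCc3ccccc3)c(OC)c2)c(Cc2c(OCc3ccccc3)cc(CBr)cc2OC)c(OCc2ccccc2)c1 | intermediate
22 | tetra-O-benzyl bis(dithiane) | COc1cc(CC2(SCCCS2)c2ccc(OCc3ccccc3)c(OC)c2)c(Cc2c(OCc3ccccc3)cc(CC3(SCCCS3)c3ccc(OCc4ccccc4)c(OC)c3)cc2OC)c(OCc2ccccc2)c1 | intermediate
23 | tetra-O-benzyl target | COc1cc(CCc2ccc(OCc3ccccc3)c(OC)c2)c(Cc2c(OCc3ccccc3)cc(CCc3ccc(OCc4ccccc4)c(OC)c3)cc2OC)c(OCc2ccccc2)c1 | intermediate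
24 | CNP0079001.0: 2-({2-hydroxy-4-[2-(4-hydroxy-3-methoxyphenyl)ethyl]-6-methoxyphenyl}methyl)-3-[2-(4-hydroxy-3-methoxyphenyl)ethyl]-5-methoxyphenol | COc1cc(O)c(Cc2c(O)cc(CCc3ccc(O)c(OC)c3)cc2OC)c(CCc2ccc(O)c(OC)c2)c1 | target

**Totals**

Total step count: 15.
Longest linear sequence: 11 steps (steps 4–11, then 13–15, from methyl 4-bromo-3,5-dihydroxybenzoate).

**Steps most likely to fail**

1. Step 13. Single-electron transfer from the dithiane anion to the benzylic bromides could divert material into radical coupling and reduction, or the second alkylation could stall. The fallback reverses the roles and makes each bridge as an alkene. It sets out from dibromide 15 and returns at target 24. Arbuzov reaction with P(OEt)3 (neat, 130 °C) should give the tetraethyl bis(phosphonate) F1. Twofold Horner–Wadsworth–Emmons olefination with O-benzylvanillin 16 (NaH, THF, 0 °C → rt) should give the bis-(E)-stilbene F2. Hydrogenation (H2, Pd/C, EtOAc–MeOH) saturates both alkenes and cleaves all four benzyl ethers, giving 24 directly.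

2. Step 9. Acid-promoted loss of the benzyl ethers, or Friedel–Crafts capture of the benzhydryl cation before hydride transfer, could erode the reduction. The fallback cleaves the benzylic C–O bond by electron transfer in base, with no cation and no acid. It sets out from lactone 12 and returns at hydroxy acid 13. Zn dust in refluxing aqueous NaOH–pyridine should give the silyl-protected benzylbenzoic acid F3. Bu4NF in THF then removes the silyl ether to give 13; if the silyl ether is already lost in the hot base, 13 is obtained at once.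

3. Step 14. C–S hydrogenolysis may stop short at the two hindered thioketal carbons, benzyl ethers may be lost unevenly, and sulfur carried over may poison the palladium of step 15. The fallback removes sulfur by hydrolysis and the oxygen by hydrogenolysis. It sets out from bis(dithiane) 22 and returns at target 24. MeI and CaCO3 in aqueous MeCN (45 °C) should unmask the bis(deoxybenzoin) diketone F4. Hydrogenation over Pd/C in AcOH with a trace of HClO4 then reduces both para-oxygenated aryl ketones to CH2 and cleaves the four benzyl ethers, giving 24.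

**Further compounds**

F1 | step 13 | tetraethyl bis(phosphonate) of the diarylmethane core | CCOP(=O)(OCC)Cc1cc(OC)cc(OCc2ccccc2)c1Cc1c(OC)cc(CP(=O)(OCC)OCC)cc1OCc1ccccc1
F2 | step 13 | tetra-O-benzyl bis-(E)-stilbene | COc1cc(/C=C/c2ccc(OCc3ccccc3)c(OC)c2)c(Cc2c(OCc3ccccc3)cc(/C=C/c3ccc(OCc4ccccc4)c(OC)c3)cc2OC)c(OCc2ccccc2)c1
F3 | step 9 | 3-(benzyloxy)-2-{[2-(benzyloxy)-4-({[tert-butyl(dimethyl)silyl]oxy}methyl)-6-methoxyphenyl]methyl}-5-methoxybenzoic acid | OC(=O)c1cc(OC)cc(OCc2ccccc2)c1Cc1c(OC)cc(CO[Si](C)(C)C(C)(C)C)cc1OCc1ccccc1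
F4 | step 14 | tetra-O-benzyl bis(deoxybenzoin) diketone | COc1cc(CC(=O)c2ccc(OCc3ccccc3)c(OC)c2)c(Cc2c(OCc3ccccc3)cc(CC(=O)c3ccc(OCc4ccccc4)c(OC)c3)cc2OC)c(OCc2ccccc2)c1
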